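## Retrosynthetic overview
1. Target 40 ⇐ tetraol bis(benzyl ether) 39 by desilylation and then hydrogenolysis. 39 ⇐ erythro alcohol 38 ⇐ Mitsunobu inversion at C7'' of the threo series 34–36.
2. The key C7''–C8'' bond comes from an Evans syn glycolate aldol between the olivil-derived aryloxyacetyl imide 31 (fragment A) and O-benzylvanillin 5 (fragment B).
3. 31 ⇐ selectively unmasked 4'-phenol 25 + ethyl bromoacetate 26 + (R)-auxiliary 29. 25 ⇐ α-hydroxy-γ-lactone 21 by lactone → lactol → oxolane deoxygenation.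
4. 21 ⇐ lactone 13 by enolate benzylation (bromide 17, from vanillin) followed by enolate hydroxylation, both anti to the C8 side chain. 13 ⇐ Evans syn aldol (C7–C8) of succinyl imide 4 with 5, then lactonisation.
5. Ring order: only one ring is built, the γ-lactone (step 3), which is later reduced to the oxolane (steps 12–13). The three arenes are bought.

Assumption: the SMILES is taken literally as (7S,8R,8'S,7''R,8''S), which is (−)-olivil 4'-O-(erythro-guaiacylglycer-8''-yl) ether.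

Lignan numbering: C7 = ArCH–O, C8 = CH bearing C9H2OH, C7' = benzylic CH2, C8' = carbinol carbon, C9' = ring OCH2, C7''–C9'' = glycerol chain.

Abbreviations: Bn = benzyl, TBDPS = tert-butyldiphenylsilyl, TES = triethylsilyl, TBS = tert-butyldimethylsilyl, PPTS = pyridinium p-toluenesulfonate, DIAD = diisopropyl azodicarboxylate.

## Route

Step 1
Reactants: 1 (S)-4-benzyl-1,3-oxazolidin-2-one; 2 methyl 4-chloro-4-oxobutanoate
Product: 4 methyl 4-[(4S)-4-benzyl-2-oxo-1,3-oxazolidin-3-yl]-4-oxobutanoate, via N-lithio oxazolidinone 3 (not isolated)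
Conditions: n-BuLi (1.05 equiv), THF, −78 °C; then 2, −78 → 0 °C
Reagents that add atoms: none
Why: N-acylation of the lithiated oxazolidinone by the acid chloride is fast at −78 °C, the methyl ester is far less electrophilic, and the auxiliary stereocentre is not touched.

Step 2
Reactants: 4 succinyl imide; 5 4-(benzyloxy)-3-methoxybenzaldehyde (O-benzylvanillin)
Product: 8 methyl (3S,4S)-3-{[(4S)-4-benzyl-2-oxo-1,3-oxazolidin-3-yl]carbonyl}-4-[4-(benzyloxy)-3-methoxyphenyl]-4-hydroxybutanoate (syn aldol), via Z-dibutylboron enolate 6 (not isolated), via dibutylboron aldolate 7 (not isolated)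
Conditions: Bu2BOTf (1.2 equiv), i-Pr2NEt (1.4 equiv), CH2Cl2, 0 °C; 5, −78 → 0 °C; pH 7 buffer, MeOH, 30% H2O2, 0 °C
Reagents that add atoms: none
Why: In this Evans syn aldol the imide (not the ester) is enolised to the Z-boron enolate, which adds through a Zimmerman–Traxler chair on the face away from the auxiliary benzyl group, forming C7–C8 and setting C7 (S) and C8 (the final R centre) together.

Step 3
Reactants: 8 syn aldol
Product: 9 (4S)-4-benzyl-3-{[(2S,3S)-2-[4-(benzyloxy)-3-methoxyphenyl]-5-oxooxolan-3-yl]carbonyl}-1,3-oxazolidin-2-one (7,8-trans lactone)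
Conditions: PPTS (10 mol %), toluene, 60 °C
Reagents that add atoms: none
Why: Acid-catalysed lactonisation of a γ-hydroxy ester is strongly favoured, the syn aldol maps onto the 7,8-trans lactone with the C7–O bond retained, and trans is also the thermodynamic isomer.

Step 4
Reactants: 9 lactone imide
Product: 11 (2S,3S)-2-[4-(benzyloxy)-3-methoxyphenyl]-5-oxooxolane-3-carboxylic acid, via peroxy acid 10 (not isolated)
Conditions: LiOH (2 equiv), 30% H2O2 (5 equiv), THF/H2O 3:1, 0 °C; aq. Na2SO3; 1 M HCl to pH 2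
Reagents that add atoms: hydrogen peroxide (acting as LiOOH), OO
Why: Hydroperoxide-mediated auxiliary cleavage attacks the exocyclic imide carbonyl selectively, any opened lactone recloses on acidification, and the already trans C8 centre has no driving force to epimerise.

Step 5
Reactants: 11 lactone acid
Product: 12 (4R,5S)-5-[4-(benzyloxy)-3-methoxyphenyl]-4-(hydroxymethyl)oxolan-2-one
Conditions: BH3·SMe2 (1.5 equiv), THF, 0 °C → rt; MeOH quench
Reagents that add atoms: none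
Why: In this chemoselective borane reduction the free acid reacts through its acyloxyborane much faster than the lactone, and the non-basic medium avoids translactonisation, so both stereocentres are unchanged.

Step 6
Reactants: 12 hydroxymethyl lactone
Product: 13 (4R,5S)-5-[4-(benzyloxy)-3-methoxyphenyl]-4-[(TBDPS-oxy)methyl]oxolan-2-one
Conditions: TBDPSCl (1.1 equiv), imidazole (2.2 equiv), DMF, 0 °C → rt
Reagents that add atoms: tert-butyl(chloro)diphenylsilane, CC(C)(C)[Si](Cl)(c1ccccc1)c1ccccc1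
Why: Imidazole-promoted silylation of the only hydroxyl is mild enough to leave the lactone alone, and it installs a bulky, Lewis-acid-tolerant group that later shields one ring face.

Step 7
Reactants: 14 vanillin
Product: 15 4-(allyloxy)-3-methoxybenzaldehyde
Conditions: allyl bromide (1.2 equiv), K2CO3 (1.5 equiv), DMF, rt
Reagents that add atoms: allyl bromide, C=CCBr
Why: Williamson ether synthesis on the acidic phenol gives an allyl ether that is orthogonal to benzyl and silyl groups.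

Step 8
Reactants: 15 O-allylvanillin
Product: 16 [4-(allyloxy)-3-methoxyphenyl]methanol
Conditions: NaBH4 (0.5 equiv), MeOH, 0 °C
Reagents that add atoms: none
Why: Borohydride reduction of an aromatic aldehyde is quantitative and leaves the allyl ether untouched.

Step 9
Reactants: 16 benzylic alcohol
Product: 17 1-(allyloxy)-4-(bromomethyl)-2-methoxybenzene
Conditions: PBr3 (0.4 equiv), Et2O, 0 °C; used freshly prepared
Reagents that add atoms: phosphorus tribromide, BrP(Br)Br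
Why: Bromide displaces the phosphite ester (nucleophilic substitution) rapidly at an electron-rich primary benzylic carbon.

Step 10
Reactants: 13 lactone; 17 benzylic bromide
Product: 19 (3S,4R,5S)-3-[4-(allyloxy)-3-methoxybenzyl]-5-[4-(benzyloxy)-3-methoxyphenyl]-4-[(TBDPS-oxy)methyl]oxolan-2-one, via lithium enolate 18 (not isolated)
Conditions: LiN(SiMe3)2 (1.1 equiv), THF, −78 °C; 17 (1.3 equiv), DMPU, −78 → −30 °C
Reagents that add atoms: none
Why: In this lactone enolate alkylation (SN2) the bromide enters anti to the C8 side chain to give the 8,8'-trans product, no β-leaving group is present, and the new C8' configuration is provisional because step 11 erases it.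

Step 11
Reactants: 19 α-benzyl lactone
Product: 21 (3S,4R,5S)-3-[4-(allyloxy)-3-methoxybenzyl]-5-[4-(benzyloxy)-3-methoxyphenyl]-3-hydroxy-4-[(TBDPS-oxy)methyl]oxolan-2-one, via potassium enolate 20 (not isolated)
Conditions: KN(SiMe3)2 (1.3 equiv), THF, −78 °C; 2-(phenylsulfonyl)-3-phenyloxaziridine (1.5 equiv), −78 °C; AcOH quench
Reagents that add atoms: 2-(phenylsulfonyl)-3-phenyloxaziridine, O=S(=O)(c1ccccc1)N1OC1c1ccccc1
Why: In this Davis enolate oxidation the planar enolate takes oxygen on the face anti to the adjacent CH2OTBDPS group, so OH ends trans and the benzyl group cis to C9, which is the required 8'S centre.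

Step 12
Reactants: 21 α-hydroxy lactone
Product: 22 (3S,4R,5S)-3-[4-(allyloxy)-3-methoxybenzyl]-5-[4-(benzyloxy)-3-methoxyphenyl]-4-[(TBDPS-oxy)methyl]oxolane-2,3-diol (lactol; both C2 anomers)
Conditions: i-Bu2AlH (3 equiv), CH2Cl2, −78 °C; aq. potassium sodium tartrate
Reagents that add atoms: none
Why: Partial lactone reduction stops at the stable aluminium hemiacetal at −78 °C after the first equivalent has deprotonated the tertiary OH, and the new anomeric centre does not matter.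

Step 13
Reactants: 22 lactol
Product: 23 (3S,4R,5S)-3-[4-(allyloxy)-3-methoxybenzyl]-5-[4-(benzyloxy)-3-methoxyphenyl]-4-[(TBDPS-oxy)methyl]oxolan-3-ol (4'-O-allyl-4-O-benzyl-9-O-TBDPS-olivil)
Conditions: Et3SiH (5 equiv), BF3·OEt2 (2 equiv), CH2Cl2, −78 → −40 °C; aq. NaHCO3
Reagents that add atoms: none
Why: In this ionic reduction of a lactol, BF3 ionises the anomeric OH to an oxocarbenium ion that premixed Et3SiH traps faster than the benzylic C7–O bond can ionise at low temperature, so C9' becomes CH2 and C7, C8 and C8' are untouched.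

Step 14
Reactants: 23 tertiary alcohol
Product: 24 8'-O-TES ether of 23 (4'-O-allyl-4-O-benzyl-9-O-TBDPS-8'-O-TES-olivil)
Conditions: TESOTf (1.5 equiv), 2,6-lutidine (2.5 equiv), CH2Cl2, 0 °C
Reagents that add atoms: triethylsilyl triflate, CC[Si](CC)(CC)OS(=O)(=O)C(F)(F)F
Why: Silyl triflate silylation is strong enough for a hindered tertiary alcohol, and it removes the only protic site that would consume Bu2BOTf in step 19.

Step 15
Reactants: 24 allyl ether
Product: 25 4-O-benzyl-9-O-TBDPS-8'-O-TES-olivil (free 4'-phenol)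
Conditions: Pd(PPh3)4 (5 mol %), morpholine (5 equiv), THF, rt
Reagents that add atoms: none
Why: In this Tsuji–Trost deallylation, zerovalent palladium ionises only the aryl allyl ether to a π-allyl complex that morpholine captures, leaving benzyl and silyl ethers intact.

Step 16
Reactants: 25 phenol; 26 ethyl bromoacetate
Product: 27 ethyl 2-[(4-O-benzyl-9-O-TBDPS-8'-O-TES-olivil-4'-yl)oxy]acetate
Conditions: 26 (1.3 equiv), K2CO3 (2 equiv), DMF, rt
Reagents that add atoms: none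
Why: Williamson ether synthesis with an activated α-bromo ester is fast at the only acidic OH and builds the O–C8''–C9'' unit.

Step 17
Reactants: 27 ester
Product: 28 2-[(4-O-benzyl-9-O-TBDPS-8'-O-TES-olivil-4'-yl)oxy]acetic acid
Conditions: LiOH·H2O (3 equiv), THF/H2O 3:1, 0 °C → rt; 1 M HCl to pH 4 at 0 °C
Reagents that add atoms: lithium hydroxide, [Li+].[OH-]
Why: Saponification of an unhindered aryloxyacetate is quick, and the mild, cold acidification keeps all three ether protecting groups.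

Step 18
Reactants: 28 acid; 29 (R)-4-benzyl-1,3-oxazolidin-2-one
Product: 31 (4R)-4-benzyl-3-{2-[(4-O-benzyl-9-O-TBDPS-8'-O-TES-olivil-4'-yl)oxy]acetyl}-1,3-oxazolidin-2-one, via mixed pivalic anhydride 30 (not isolated)
Conditions: t-BuCOCl (1.1 equiv), Et3N (2.5 equiv), THF, −20 °C; LiCl (1.2 equiv), 29 (1.1 equiv), −20 °C → rt
Reagents that add atoms: none
Why: In this mixed-anhydride N-acylation, the LiCl-activated oxazolidinone attacks the less hindered aryloxyacetyl carbonyl under conditions with no strong base.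

Step 19
Reactants: 31 aryloxyacetyl imide (fragment A); 5 O-benzylvanillin (fragment B)
Product: 34 (4R)-4-benzyl-3-{(2R,3S)-3-[4-(benzyloxy)-3-methoxyphenyl]-3-hydroxy-2-[(4-O-benzyl-9-O-TBDPS-8'-O-TES-olivil-4'-yl)oxy]propanoyl}-1,3-oxazolidin-2-one (syn aldol), via Z-dibutylboron enolate 32 (not isolated), via dibutylboron aldolate 33 (not isolated)
Conditions: Bu2BOTf (1.3 equiv), i-Pr2NEt (1.5 equiv), CH2Cl2, −78 → 0 °C; 5 (1.5 equiv), −78 → 0 °C; pH 7 buffer, MeOH, 30% H2O2, 0 °C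
Reagents that add atoms: none
Why: In this Evans syn glycolate aldol, the Z-boron enolate of the 2-methoxyphenoxyacetyl-type imide reacts through a Zimmerman–Traxler chair under (R)-auxiliary control, forming C7''–C8'' and setting the final 8''S centre together with a 7''S carbinol that step 22 inverts.

Step 20
Reactants: 34 syn aldol
Product: 35 (7''S,8''S)-threo 1,3-diol (C9''H2OH and C7''HOH free; 4,4'''-di-O-benzyl; 9-O-TBDPS; 8'-O-TES)
Conditions: NaBH4 (4 equiv), THF/H2O 4:1, 0 °C → rt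
Reagents that add atoms: none
Why: Reductive auxiliary cleavage by borohydride attacks the activated exocyclic imide carbonyl and takes it to the primary alcohol without touching C7'' or C8''.

Step 21
Reactants: 35 threo diol
Product: 36 9''-O-TBS ether of 35 (7''S,8''S; secondary benzylic OH free)
Conditions: TBSCl (1.1 equiv), imidazole (2 equiv), CH2Cl2, 0 °C
Reagents that add atoms: tert-butyl(chloro)dimethylsilane, CC(C)(C)[Si](C)(C)Cl
Why: Sterically controlled selective silylation takes the primary alcohol far faster than the flanked secondary benzylic one.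

Step 22
Reactants: 36 threo alcohol
Product: 37 (7''R,8''S)-erythro 7''-O-(4-nitrobenzoate) of the 9''-O-TBS ether
Conditions: 4-O2NC6H4CO2H (3 equiv), PPh3 (3 equiv), DIAD (3 equiv), toluene, −20 °C → rt
Reagents that add atoms: 4-nitrobenzoic acid, O=C(O)c1ccc([N+](=O)[O-])cc1
Why: In this Mitsunobu inversion, the acidic carboxylate displaces the oxyphosphonium group of the only free OH by SN2, turning 7''S into 7''R (threo to erythro), while the non-polar solvent and low temperature suppress ionisation.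

Step 23
Reactants: 37 nitrobenzoate
Product: 38 (7''R,8''S)-erythro alcohol (9''-O-TBS; 9-O-TBDPS; 8'-O-TES; 4,4'''-di-O-benzyl)
Conditions: K2CO3 (0.3 equiv), MeOH/THF 2:1, 0 °C → rt
Reagents that add atoms: none
Why: Base-catalysed transesterification cleaves the activated ester at the acyl–oxygen bond, so the C7''–O bond and its new configuration are retained and alkyl silyl ethers survive.

Step 24
Reactants: 38 tris-silyl ether
Product: 39 4,4'''-di-O-benzyl derivative of the target (tetraol; 7S,8R,8'S,7''R,8''S)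
Conditions: Bu4NF (6 equiv), AcOH (6 equiv), THF, rt → 40 °C
Reagents that add atoms: none
Why: Fluoride desilylation removes TBS, TES and TBDPS in one operation, and it is run while both phenols are still benzylated so that no quinone methide can form from the β-aryl ether unit.

Step 25
Reactants: 39 bis(benzyl ether)
Product: 40 target, (−)-olivil 4'-O-[(7''R,8''S)-erythro-guaiacylglycer-8''-yl] ether
Conditions: H2 (1 atm), 10% Pd/C, EtOAc/EtOH 1:1, rt, stopped at full conversion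
Reagents that add atoms: none
Why: Catalytic hydrogenolysis cleaves aryl benzyl ethers much faster under neutral conditions at 1 atm than the secondary benzylic alcohol or the 2-aryl-oxolane C–O bond, so all five stereocentres are delivered intact.

## Compound list
1 | (S)-4-benzyl-1,3-oxazolidin-2-one | O=C1N[C@@H](Cc2ccccc2)CO1 | starting material
2 | methyl 4-chloro-4-oxobutanoate | COC(=O)CCC(=O)Cl | starting material
3 | N-lithio-(S)-4-benzyl-1,3-oxazolidin-2-one | [Li]N1C(=O)OC[C@@H]1Cc1ccccc1 | intermediate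
4 | methyl 4-[(4S)-4-benzyl-2-oxo-1,3-oxazolidin-3-yl]-4-oxobutanoate | COC(=O)CCC(=O)N1C(=O)OC[C@@H]1Cc1ccccc1 | intermediate
5 | 4-(benzyloxy)-3-methoxybenzaldehyde | COc1cc(C=O)ccc1OCc1ccccc1 | starting material
6 | Z-dibutylboron enolate of 4 | CCCCB(CCCC)O/C(=C\CC(=O)OC)N1C(=O)OC[C@@H]1Cc1ccccc1 | intermediate
7 | dibutylboron aldolate of 8 | CCCCB(CCCC)O[C@H](c1ccc(OCc2ccccc2)c(OC)c1)[C@H](CC(=O)OC)C(=O)N1C(=O)OC[C@@H]1Cc1ccccc1 | intermediate
8 | methyl (3S,4S)-3-{[(4S)-4-benzyl-2-oxo-1,3-oxazolidin-3-yl]carbonyl}-4-[4-(benzyloxy)-3-methoxyphenyl]-4-hydroxybutanoate | O[C@H](c1ccc(OCc2ccccc2)c(OC)c1)[C@H](CC(=O)OC)C(=O)N1C(=O)OC[C@@H]1Cc1ccccc1 | intermediate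
9 | (4S)-4-benzyl-3-{[(2S,3S)-2-[4-(benzyloxy)-3-methoxyphenyl]-5-oxooxolan-3-yl]carbonyl}-1,3-oxazolidin-2-one | C1C(=O)O[C@H](c2ccc(OCc3ccccc3)c(OC)c2)[C@H]1C(=O)N1C(=O)OC[C@@H]1Cc1ccccc1 | intermediate
10 | (2S,3S)-2-[4-(benzyloxy)-3-methoxyphenyl]-5-oxooxolane-3-carboperoxoic acid | C1C(=O)O[C@H](c2ccc(OCc3ccccc3)c(OC)c2)[C@H]1C(=O)OO | intermediate
11 | (2S,3S)-2-[4-(benzyloxy)-3-methoxyphenyl]-5-oxooxolane-3-carboxylic acid | C1C(=O)O[C@H](c2ccc(OCc3ccccc3)c(OC)c2)[C@H]1C(=O)O | intermediate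
12 | (4R,5S)-5-[4-(benzyloxy)-3-methoxyphenyl]-4-(hydroxymethyl)oxolan-2-one | C1C(=O)O[C@H](c2ccc(OCc3ccccc3)c(OC)c2)[C@H]1CO | intermediate
13 | (4R,5S)-5-[4-(benzyloxy)-3-methoxyphenyl]-4-[(TBDPS-oxy)methyl]oxolan-2-one | C1C(=O)O[C@H](c2ccc(OCc3ccccc3)c(OC)c2)[C@H]1CO[Si](c1ccccc1)(c1ccccc1)C(C)(C)C | intermediate
14 | vanillin | COc1cc(C=O)ccc1O | starting material
15 | 4-(allyloxy)-3-methoxybenzaldehyde | C=CCOc1ccc(C=O)cc1OC | intermediate
16 | [4-(allyloxy)-3-methoxyphenyl]methanol | C=CCOc1ccc(CO)cc1OC | intermediate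
17 | 1-(allyloxy)-4-(bromomethyl)-2-methoxybenzene | C=CCOc1ccc(CBr)cc1OC | intermediate
18 | lithium enolate of 13 | C1=C(O[Li])O[C@H](c2ccc(OCc3ccccc3)c(OC)c2)[C@H]1CO[Si](c1ccccc1)(c1ccccc1)C(C)(C)C | intermediate
19 | (3S,4R,5S)-3-[4-(allyloxy)-3-methoxybenzyl]-5-[4-(benzyloxy)-3-methoxyphenyl]-4-[(TBDPS-oxy)methyl]oxolan-2-one | C=CCOc1ccc(C[C@@H]2C(=O)O[C@H](c3ccc(OCc4ccccc4)c(OC)c3)[C@H]2CO[Si](c2ccccc2)(c2ccccc2)C(C)(C)C)cc1OC | intermediate
20 | potassium enolate of 19 | C=CCOc1ccc(CC2=C(O[K])O[C@H](c3ccc(OCc4ccccc4)c(OC)c3)[C@H]2CO[Si](c2ccccc2)(c2ccccc2)C(C)(C)C)cc1OC | intermediate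
21 | (3S,4R,5S)-3-[4-(allyloxy)-3-methoxybenzyl]-5-[4-(benzyloxy)-3-methoxyphenyl]-3-hydroxy-4-[(TBDPS-oxy)methyl]oxolan-2-one | C=CCOc1ccc(C[C@@]2(O)C(=O)O[C@H](c3ccc(OCc4ccccc4)c(OC)c3)[C@H]2CO[Si](c2ccccc2)(c2ccccc2)C(C)(C)C)cc1OC | intermediate
22 | (3S,4R,5S)-3-[4-(allyloxy)-3-methoxybenzyl]-5-[4-(benzyloxy)-3-methoxyphenyl]-4-[(TBDPS-oxy)methyl]oxolane-2,3-diol (C2 anomers) | C=CCOc1ccc(C[C@@]2(O)C(O)O[C@H](c3ccc(OCc4ccccc4)c(OC)c3)[C@H]2CO[Si](c2ccccc2)(c2ccccc2)C(C)(C)C)cc1OC | intermediate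
23 | (3S,4R,5S)-3-[4-(allyloxy)-3-methoxybenzyl]-5-[4-(benzyloxy)-3-methoxyphenyl]-4-[(TBDPS-oxy)methyl]oxolan-3-ol | C=CCOc1ccc(C[C@@]2(O)CO[C@H](c3ccc(OCc4ccccc4)c(OC)c3)[C@H]2CO[Si](c2ccccc2)(c2ccccc2)C(C)(C)C)cc1OC | intermediate
24 | 8'-O-TES ether of 23 | C=CCOc1ccc(C[C@@]2(O[Si](CC)(CC)CC)CO[C@H](c3ccc(OCc4ccccc4)c(OC)c3)[C@H]2CO[Si](c2ccccc2)(c2ccccc2)C(C)(C)C)cc1OC | intermediate
25 | 4-O-benzyl-9-O-TBDPS-8'-O-TES-olivil (free 4'-phenol) | Oc1ccc(C[C@@]2(O[Si](CC)(CC)CC)CO[C@H](c3ccc(OCc4ccccc4)c(OC)c3)[C@H]2CO[Si](c2ccccc2)(c2ccccc2)C(C)(C)C)cc1OC | intermediate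
26 | ethyl bromoacetate | CCOC(=O)CBr | starting material
27 | ethyl 2-[(4-O-benzyl-9-O-TBDPS-8'-O-TES-olivil-4'-yl)oxy]acetate | CCOC(=O)COc1ccc(C[C@@]2(O[Si](CC)(CC)CC)CO[C@H](c3ccc(OCc4ccccc4)c(OC)c3)[C@H]2CO[Si](c2ccccc2)(c2ccccc2)C(C)(C)C)cc1OC | intermediate
28 | 2-[(4-O-benzyl-9-O-TBDPS-8'-O-TES-olivil-4'-yl)oxy]acetic acid | OC(=O)COc1ccc(C[C@@]2(O[Si](CC)(CC)CC)CO[C@H](c3ccc(OCc4ccccc4)c(OC)c3)[C@H]2CO[Si](c2ccccc2)(c2ccccc2)C(C)(C)C)cc1OC | intermediate
29 | (R)-4-benzyl-1,3-oxazolidin-2-one | O=C1N[C@H](Cc2ccccc2)CO1 | starting material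
30 | mixed anhydride of 28 and pivalic acid | CC(C)(C)C(=O)OC(=O)COc1ccc(C[C@@]2(O[Si](CC)(CC)CC)CO[C@H](c3ccc(OCc4ccccc4)c(OC)c3)[C@H]2CO[Si](c2ccccc2)(c2ccccc2)C(C)(C)C)cc1OC | intermediate
31 | (4R)-4-benzyl-3-{2-[(4-O-benzyl-9-O-TBDPS-8'-O-TES-olivil-4'-yl)oxy]acetyl}-1,3-oxazolidin-2-one | O=C(COc1ccc(C[C@@]2(O[Si](CC)(CC)CC)CO[C@H](c3ccc(OCc4ccccc4)c(OC)c3)[C@H]2CO[Si](c2ccccc2)(c2ccccc2)C(C)(C)C)cc1OC)N1C(=O)OC[C@H]1Cc1ccccc1 | intermediate
32 | Z-dibutylboron enolate of 31 | CCCCB(CCCC)O/C(=C\Oc1ccc(C[C@@]2(O[Si](CC)(CC)CC)CO[C@H](c3ccc(OCc4ccccc4)c(OC)c3)[C@H]2CO[Si](c2ccccc2)(c2ccccc2)C(C)(C)C)cc1OC)N1C(=O)OC[C@H]1Cc1ccccc1 | intermediate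
33 | dibutylboron aldolate of 34 | COc1cc([C@H](OB(CCCC)CCCC)[C@H](C(=O)N2C(=O)OC[C@H]2Cc2ccccc2)Oc2ccc(C[C@@]3(O[Si](CC)(CC)CC)CO[C@H](c4ccc(OCc5ccccc5)c(OC)c4)[C@H]3CO[Si](c4ccccc4)(c4ccccc4)C(C)(C)C)cc2OC)ccc1OCc1ccccc1 | intermediate
34 | (2R,3S)-syn aldol imide (7''S; C8'' as in the target) | COc1cc([C@H](O)[C@H](C(=O)N2C(=O)OC[C@H]2Cc2ccccc2)Oc2ccc(C[C@@]3(O[Si](CC)(CC)CC)CO[C@H](c4ccc(OCc5ccccc5)c(OC)c4)[C@H]3CO[Si](c4ccccc4)(c4ccccc4)C(C)(C)C)cc2OC)ccc1OCc1ccccc1 | intermediate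
35 | (7''S,8''S)-threo 1,3-diol | COc1cc([C@H](O)[C@H](CO)Oc2ccc(C[C@@]3(O[Si](CC)(CC)CC)CO[C@H](c4ccc(OCc5ccccc5)c(OC)c4)[C@H]3CO[Si](c4ccccc4)(c4ccccc4)C(C)(C)C)cc2OC)ccc1OCc1ccccc1 | intermediate
36 | (7''S,8''S)-threo 9''-O-TBS ether | COc1cc([C@H](O)[C@H](CO[Si](C)(C)C(C)(C)C)Oc2ccc(C[C@@]3(O[Si](CC)(CC)CC)CO[C@H](c4ccc(OCc5ccccc5)c(OC)c4)[C@H]3CO[Si](c4ccccc4)(c4ccccc4)C(C)(C)C)cc2OC)ccc1OCc1ccccc1 | intermediate
37 | (7''R,8''S)-erythro 7''-O-(4-nitrobenzoate) | COc1cc([C@@H](OC(=O)c2ccc([N+](=O)[O-])cc2)[C@H](CO[Si](C)(C)C(C)(C)C)Oc2ccc(C[C@@]3(O[Si](CC)(CC)CC)CO[C@H](c4ccc(OCc5ccccc5)c(OC)c4)[C@H]3CO[Si](c4ccccc4)(c4ccccc4)C(C)(C)C)cc2OC)ccc1OCc1ccccc1 | intermediate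
38 | (7''R,8''S)-erythro alcohol, fully protected elsewhere | COc1cc([C@@H](O)[C@H](CO[Si](C)(C)C(C)(C)C)Oc2ccc(C[C@@]3(O[Si](CC)(CC)CC)CO[C@H](c4ccc(OCc5ccccc5)c(OC)c4)[C@H]3CO[Si](c4ccccc4)(c4ccccc4)C(C)(C)C)cc2OC)ccc1OCc1ccccc1 | intermediate
39 | 4,4'''-di-O-benzyl target (tetraol) | COc1cc([C@@H](O)[C@H](CO)Oc2ccc(C[C@@]3(O)CO[C@H](c4ccc(OCc5ccccc5)c(OC)c4)[C@H]3CO)cc2OC)ccc1OCc1ccccc1 | intermediate
40 | CNP0350466.2, (7S,8R,8'S,7''R,8''S) | COc1cc([C@@H](O)[C@H](CO)Oc2ccc(C[C@@]3(O)CO[C@H](c4ccc(O)c(OC)c4)[C@H]3CO)cc2OC)ccc1O | target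

## Step count and risks
Total steps: 25. Longest linear sequence: 22 (steps 1–6 and 10–25). Steps 7–9 form a three-step side branch.

**Risk 1, step 11.** The enolate is hindered and fully substituted, so both conversion and facial ratio are uncertain.
- The fallback sets out from 19 and comes back at 22.
- Instead of oxidising an enolate, 19 is first reduced with i-Bu2AlH (toluene, −78 °C) to the 8'-deoxy lactol F1.
- This is dehydrated (MsCl, Et3N, CH2Cl2, −40 °C → reflux) to the 4-benzyl-2,3-dihydrofuran F2.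
- This electron-rich enol ether is epoxidised within minutes by dimethyldioxirane (1.05 equiv, acetone/CH2Cl2, −78 → 0 °C) on the face anti to the C9 side chain, giving the 8',9'-epoxide F3. The allyl ether reacts far more slowly.
- Water (THF/H2O, 0 °C) opens the epoxide at the acetal carbon C9' to give lactol 22 with the C8'–O bond already in place.

**Risk 2, step 13.** The Lewis acid may ionise the 2-aryl-oxolane, or the electron-rich benzyl ring may capture the cation in a Friedel–Crafts reaction.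
- The fallback sets out from 21 and comes back at 23.
- LiAlH4 (THF, 0 °C) opens the lactone to the 7,8',9'-triol F4.
- The ring is then closed from the other end, by forming the C7–O bond. Catalytic camphorsulfonic acid (CH2Cl2, 0 °C, short time) ionises only the electron-rich benzylic C7–OH.
- The primary C9'–OH captures the cation in a 5-exo closure, and the 7,8-trans oxolane 23 is the favoured product.

**Risk 3, step 22.** Partial SN1 scrambling or elimination can occur at the electron-rich benzylic carbinol.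
- The fallback sets out from 36 and comes back at 38.
- Dess–Martin periodinane (NaHCO3, CH2Cl2, 0 °C) gives the α-aryloxy aryl ketone F5.
- Zn(BH4)2 (Et2O, −30 °C) reduces it under Cram-chelate control. Zinc is held by the ketone and the 8''-aryloxy oxygen, and hydride arrives from the side of H-8''.
- This gives the anti, that is erythro (7''R,8''S), alcohol 38 directly, so steps 22 and 23 are bypassed.

## Further compounds
F1 | step 11 | (3S,4R,5S)-3-[4-(allyloxy)-3-methoxybenzyl]-5-[4-(benzyloxy)-3-methoxyphenyl]-4-[(TBDPS-oxy)methyl]oxolan-2-ol (C2 anomers) | C=CCOc1ccc(C[C@@H]2C(O)O[C@H](c3ccc(OCc4ccccc4)c(OC)c3)[C@H]2CO[Si](c2ccccc2)(c2ccccc2)C(C)(C)C)cc1OC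
F2 | step 11 | (2S,3R)-4-[4-(allyloxy)-3-methoxybenzyl]-2-[4-(benzyloxy)-3-methoxyphenyl]-3-[(TBDPS-oxy)methyl]-2,3-dihydrofuran | C=CCOc1ccc(CC2=CO[C@H](c3ccc(OCc4ccccc4)c(OC)c3)[C@H]2CO[Si](c2ccccc2)(c2ccccc2)C(C)(C)C)cc1OC
F3 | step 11 | 8',9'-epoxide of F2, epoxide oxygen anti to the C9 side chain | C=CCOc1ccc(C[C@@]23O[C@@H]2O[C@H](c2ccc(OCc4ccccc4)c(OC)c2)[C@H]3CO[Si](c2ccccc2)(c2ccccc2)C(C)(C)C)cc1OC
F4 | step 13 | (2S,3R,4S)-2-[4-(allyloxy)-3-methoxybenzyl]-4-[4-(benzyloxy)-3-methoxyphenyl]-3-[(TBDPS-oxy)methyl]butane-1,2,4-triol | C=CCOc1ccc(C[C@@](O)(CO)[C@H](CO[Si](c2ccccc2)(c2ccccc2)C(C)(C)C)[C@H](O)c2ccc(OCc3ccccc3)c(OC)c2)cc1OC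
F5 | step 22 | (8''S)-7''-ketone derived from 36 | COc1cc(C(=O)[C@H](CO[Si](C)(C)C(C)(C)C)Oc2ccc(C[C@@]3(O[Si](CC)(CC)CC)CO[C@H](c4ccc(OCc5ccccc5)c(OC)c4)[C@H]3CO[Si](c4ccccc4)(c4ccccc4)C(C)(C)C)cc2OC)ccc1OCc1ccccc1
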